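A product excess read at one moment is a trap: it belongs to that moment of the run, so I looked for a number that stays put.

all flasks: left-handed substrate 0.12 M; right-handed substrate 0.12 M; free catalyst 3.5 mM; racemization catalyst 1.2 mM

|  | reagent | added ligand | remark | time |
|---|---|---|---|---|
| Wednesday's | 0.36 M | 12 mM | the very flask that is asked about, followed so far |  |
| Saturday's | 0.36 M | 6 mM | run made earlier |  |
| flask | 0.360 M | 12 mM |  | 20 min |

| run | time / min | left-handed product / % | right-handed product / % |
|---|---|---|---|
| Wednesday's | 0.667 | 0.9 | 0.6 |
| Wednesday's | 1.33 | 2.1 | 1.2 |
| Wednesday's | 2.50 | 5.1 | 2.7 |
| Wednesday's | 4.00 | 8.2 | 0.3 |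
| Wednesday's | 8.00 | 15.2 | 1.4 |
| Saturday's | 1.50 | 3.0 | 0 |
| Saturday's | 3.00 | 5.8 | 1.2 |
| Saturday's | 6.00 | 10.3 | 2.0 |
| Saturday's | 10.0 | 17.8 | 2.7 |
| Saturday's | 20.0 | 27.8 | 6.2 |

(readings scatter by 1 percentage point)

- free catalyst is single-handed; left-handed substrate and right-handed substrate are mirror images of each other, charged as a racemate, each of them at the stated concentration
- steps that have been proposed: 2 free catalyst <-> resting dimer; reagent + free catalyst + right-handed substrate -> free catalyst + right-handed product; reagent + free catalyst + left-handed substrate -> free catalyst + left-handed product; left-handed substrate + racemization catalyst <-> right-handed substrate + racemization catalyst; free catalyst + added ligand <-> idle complex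
- an excess is the difference of the two amounts in percent of their sum
- an excess is below zero if the other one leads

- left-handed product and right-handed product together, in percent of the left-handed substrate and right-handed substrate charged together, at 20 min
- excess of left-handed product over right-handed product in the product at 20 min
- whether the exchange between left-handed substrate and right-handed substrate keeps pace with the reaction: how far the product's excess at 20 min gets from its value without exchange to its value with instant exchange (above 80 % keeps pace, below 20 % hardly takes part, else lags behind)

Saturday's flask looked nearly like Wednesday's, the flask asked about, but held half the added ligand. At 8.00 min Wednesday's total stood at 16.6 %. Midway between 6.00 min and 10.0 min, Saturday's stood at 16.4 %, so the readings showed no gap beyond their scatter. I therefore took Saturday's end total, 34.0 %, for Wednesday's flask.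

Free catalyst and reagent stand in both product-forming steps and cancel in their ratio. That ratio is then [left-handed substrate]/[right-handed substrate] times the selectivity factor s, which I took without exchange as the logarithm of the left-handed substrate's remaining share divided by the logarithm of the right-handed substrate's remaining share. Each share is one minus twice the product's percentage. On Saturday's last reading:

s = 6.13

The zero of this scale is s = 1, where the mirror images react alike and the excess is nil. This reading is soft, since it rests on a small right-handed amount with a scatter of 1 percentage point. Instant exchange would hold the excess at (s − 1)/(s + 1) = 72.0 %. Equal totals and equal s gave me Saturday's excess, 63.5 %, for Wednesday's flask. This reckoning assumes no exchange, so it could not test exchange.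

The forecast said 35 %, 66 % and exchange lags behind, an excess above mine, and warned that “the 1-point scatter allows almost anything”.

The flask gave 33.5 %, 59.1 % and exchange that hardly takes part.

    2 free catalyst ⇌ resting dimer, settled at all times (K = 140 M⁻¹)
    reagent + free catalyst + right-handed substrate → free catalyst + right-handed product (k = 12.0 M⁻² min⁻¹)
    reagent + free catalyst + left-handed substrate → free catalyst + left-handed product (k = 61.0 M⁻² min⁻¹)
    left-handed substrate + racemization catalyst ⇌ right-handed substrate + racemization catalyst, rate k4*[racemization catalyst]*[left-handed substrate] forward; the back reaction follows from the equilibrium constant (k = 2.70 M⁻¹ min⁻¹)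
    free catalyst + added ligand ⇌ idle complex (K = 71.0 M⁻¹, k = 2.30 M⁻¹ min⁻¹)

Exchange got 4.4 % of the way, and striking it out made no difference to the excess, so the forecast's middle call fell and the no-exchange rule applied. The length of the run moved the excess: it stood at 59.1 % at 20 min and at 39.0 % in a run to 200 min. With the flask's 6.86 % of right-handed product, s put left-handed product at 29.8 % and the excess at 62.5 %.

In the flask with 0.90 M of reagent, s and 15.7 % of right-handed product gave 45.1 % of left-handed product and an excess of 48.2 %. That flask itself gave 43.5 % and 46.8 %.

The readings come from a simulation from invented constants.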